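**Strategy**

Locants are those of tetracyclo[5.4.2.0^3,13.0^10,12]tridecane. The route rests on closing the cyclopentane C1–C2–C3–C13–C12 last, through the C2–C3 bond. The precursor is a tricyclic enone (C4=O, C3=C13) in which the cyclobutane, the cyclohexene ring (C7–C10, C12, C13) and the enone ring are complete and C2 hangs as an endo CH2Br on cyclobutane carbon C1. Conjugate hydride addition to C13 from the convex face sets the trans C7/C13 ring fusion, which a suprafacial cycloaddition onto a cyclohexadiene could not give, and creates a C3 enolate pressed against C2; 5-exo-tet alkylation closes the ring and sets C3. The feature used is this 1,3-syn relation of C2 and C3 across C12–C13.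

Key step: step 13

Remark 1: the sense of induction of the copper–phosphoramidite catalyst in step 4 is taken to give 7 as drawn; the mirror-image ligand is used otherwise.
Remark 2: C6 is not controlled before step 16; 17–23 are drawn as the C6 epimer with the ester trans to C8, and either epimer converges in step 16.

**Route**

Step 1
Reactants: 1 10-bromodec-1-ene
Product: 2 (E)-10-bromodec-2-ene
Conditions: [(C5Me5)Ru(NCMe)(L)]PF6 (1 mol%, L = 4-tert-butyl-2-(diisopropylphosphino)-1-methylimidazole), acetone, 40 °C
Reagents that add atoms: none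
Why: Ruthenium-catalysed alkene transposition by one position should stop at the (E)-2-alkene under catalyst control, and the primary bromide is inert.

Step 2
Reactants: 2 (E)-10-bromodec-2-ene
Product: 4 [(E)-dec-8-en-1-yl](trimethylsilylmethyl)zinc, via (E)-dec-8-enylzinc bromide 3 (not isolated)
Conditions: Zn dust (activated with BrCH2CH2Br and Me3SiCl), LiCl, THF, 50 °C; decanted from excess Zn; Me3SiCH2Li (1.0 equiv), −78 °C to rt; THF exchanged for PhMe, lithium salts filtered off
Reagents that add atoms: zinc, [Zn]; (trimethylsilyl)methyllithium, [Li]C[Si](C)(C)C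
Why: Direct insertion of LiCl-activated zinc into the primary bromide gives the alkylzinc bromide, and transmetalation with (trimethylsilyl)methyllithium should give the mixed diorganozinc, whose trimethylsilylmethyl group is a non-transferable ligand, so that one equivalent of the chain suffices and the salts can be removed before the copper-catalysed step.

Step 3
Reactants: 5 cyclooctatetraene
Product: 6 cyclooctatetraene monoepoxide (meso)
Conditions: mCPBA (1.0 equiv), CH2Cl2, 0 °C
Reagents that add atoms: mCPBA, OOC(=O)c1cccc(Cl)c1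
Why: Prilezhaev epoxidation of one of four equivalent double bonds should give the meso vinyl epoxide.

Step 4
Reactants: 6 cyclooctatetraene monoepoxide; 4 [(E)-dec-8-en-1-yl](trimethylsilylmethyl)zinc
Product: 7 trans-4-[(E)-dec-8-en-1-yl]cycloocta-2,5,7-trien-1-ol
Conditions: Cu(OTf)2 (3 mol%), (R)-binaphthyl-2,2′-diyl N,N-bis[(S)-1-phenylethyl]phosphoramidite (6 mol%), 4 (1.5 equiv), PhMe, −78 to 0 °C; aq NH4Cl
Reagents that add atoms: none
Why: Copper–phosphoramidite-catalysed anti-SN2′ alkylation with an organozinc reagent should desymmetrise the meso vinyl epoxide, only the decenyl group of the mixed zinc reagent being transferred; C11 is set under ligand control and the C13 hydroxyl ends trans to the chain across the ring.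

Step 5
Reactants: 7 trans-4-[(E)-dec-8-en-1-yl]cycloocta-2,5,7-trien-1-ol; 8 tributyl(iodomethyl)stannane
Product: 9 tributylstannylmethyl ether of 7
Conditions: KH, 18-crown-6 (cat.), THF, 0 °C to rt
Reagents that add atoms: none
Why: Williamson etherification of the potassium alkoxide with the primary iodide should install the stannylmethyl ether without touching the stereocentres.

Step 6
Reactants: 9 tributylstannylmethyl ether of 7
Product: 12 cis-fused [7-exo-((E)-dec-8-en-1-yl)bicyclo[4.2.0]octa-2,4-dien-8-endo-yl]methanol, via cyclooctatrienylmethanol 10 (not isolated), via exo-hydroxymethyl tautomer 11 (not isolated)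
Conditions: n-BuLi, THF, −78 °C; aq NH4Cl; rt, 12 h
Reagents that add atoms: none
Why: Tin–lithium exchange should trigger a [2,3]-Wittig–Still rearrangement that delivers C2 to C1 on the face of the departing oxygen (hence trans to the C11 chain) and leaves a 1,3,5-triene, whose disrotatory 6π electrocyclisation gives the cis-fused tautomers 11 and 12, which interconvert through 10 and are carried on together.

Step 7
Reactants: 12 cis-fused [7-exo-((E)-dec-8-en-1-yl)bicyclo[4.2.0]octa-2,4-dien-8-endo-yl]methanol (as its equilibrium mixture with 11)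
Product: 13 2,3-epoxide of 12 on the face syn to the cyclobutane
Conditions: VO(acac)2 (5 mol%), t-BuOOH, PhMe, 50 °C
Reagents that add atoms: tert-butyl hydroperoxide, CC(C)(C)OO
Why: Hydroxyl-directed vanadium-catalysed epoxidation is possible only for the endo CH2OH of 12 and should put the oxygen on the concave face of the nearer double bond C7=C13, while 11 drains into 12 through 10 at this temperature.

Step 8
Reactants: 13 2,3-epoxide of 12
Product: 14 tert-butyldimethylsilyl ether of 13
Conditions: TBSCl, imidazole, DMF, rt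
Reagents that add atoms: tert-butyldimethylsilyl chloride, CC(C)(C)[Si](C)(C)Cl
Why: Silylation masks the alcohol so that it cannot capture the allyl intermediate of the next step.

Step 9
Reactants: 14 tert-butyldimethylsilyl ether of 13
Product: 15 8-endo-[(tert-butyldimethylsilyloxy)methyl]-7-exo-[(E)-dec-8-en-1-yl]bicyclo[4.2.0]oct-4-en-2-one
Conditions: Pd(PPh3)4 (5 mol%), THF, 40 °C
Reagents that add atoms: none
Why: Zerovalent-palladium-catalysed isomerisation of the vinyl epoxide (ionisation of the allylic C7–O bond, hydride shift from C13 to C7) should give the β,γ-unsaturated ketone with C13=O and the C8=C9 double bond in place.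

Step 10
Reactants: 15 bicyclo[4.2.0]oct-4-en-2-one; 16 methyl (E)-4-oxopent-2-enoate
Product: 17 methyl 2-[8-endo-((tert-butyldimethylsilyloxy)methyl)-7-exo-((E)-dec-8-en-1-yl)-2-oxobicyclo[4.2.0]oct-4-en-3-exo-yl]-4-oxopentanoate
Conditions: LiN(i-Pr)2, THF, −78 °C; 16, −78 °C; AcOH, −78 °C
Reagents that add atoms: none
Why: Kinetic deprotonation at the doubly activated C7 gives a lithium dienolate that should add in Michael fashion through C7, from the convex face anti to the cyclobutane, to the carbon of 16 that is β to its ketone, so that H-7 ends α and C6 is attached.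

Step 11
Reactants: 17 Michael adduct
Product: 18 tricyclic enone (target skeleton without the C2–C3 bond; C4=O, C3=C13, CH2OTBS on C1)
Conditions: pyrrolidine (30 mol%), AcOH (30 mol%), 4 Å MS, PhMe, 40 °C
Reagents that add atoms: none
Why: Enamine-mediated intramolecular aldol condensation of the methyl ketone onto the C13 ketone (second stage of a Robinson annulation) should close the cyclohexenone ring under conditions mild enough to leave the C8=C9 double bond where it is.

Step 12
Reactants: 18 tricyclic enone silyl ether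
Product: 19 tricyclic enone bromide (CH2Br on C1)
Conditions: Ph3PBr2, CH2Cl2, 0 °C to rt
Reagents that add atoms: dibromotriphenylphosphorane, BrP(Br)(c1ccccc1)(c1ccccc1)c1ccccc1
Why: Dibromotriphenylphosphorane should convert the primary silyl ether directly into the primary bromide by an Appel-type SN2 displacement at C2, leaving the enone untouched.

Step 13
Reactants: 19 tricyclic enone bromide
Product: 21 methyl 11-[(E)-dec-8-en-1-yl]-4-oxotetracyclo[5.4.2.0^3,13.0^10,12]tridec-8-ene-6-carboxylate (6-epi), via silyl enol ether 20 (not isolated)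
Conditions: [(Ph3P)CuH]6 (5 mol%), PhMe2SiH, PhMe, 0 °C to rt; then (Me2N)3S Me3SiF2 (TASF), THF, −20 °C to rt
Reagents that add atoms: none
Why: Copper hydride adds hydride to the enone β-carbon C13 and the copper enolate is trapped by the silane as the regiodefined silyl enol ether 20 (C3=C4); fluoride then frees the enolate, whose carbon C3 displaces the primary bromide at C2. The closest known reaction type is the reductive alkylation of enones, in which conjugate reduction gives a regiospecific enolate that is alkylated in the same flask. One ring is closed, the cyclopentane C1–C2–C3–C13–C12, in a 5-exo-tet mode with the enolate double bond outside the new ring. C13 is controlled by the shape of the substrate, hydride entering from the convex face anti to the cyclobutane and its endo CH2Br so that H-13 is cis to H-12 and trans to H-7, and C3 is controlled by the tether, which reaches only the concave face so that H-3 is cis to H-13. The step needs 1,4- rather than 1,2-reduction, which the soft copper hydride secures, and C- rather than O-alkylation, which is secured because O-alkylation would need a bridged seven-membered enol ether. The ester, the bromide during the reduction and both isolated double bonds should be inert to the copper hydride–silane couple.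

Step 14
Reactants: 21 tetracyclic ketone
Product: 22 C4 enol triflate (4,8-diene, 6-epi)
Conditions: KN(SiMe3)2 (1.05 equiv), THF, −78 °C; PhNTf2; aq NH4Cl
Reagents that add atoms: N-phenylbis(trifluoromethanesulfonimide), O=S(=O)(N(c1ccccc1)S(=O)(=O)C(F)(F)F)C(F)(F)F
Why: Kinetic deprotonation of the ketone at the C5 methylene rather than the ring-fusion methine C3, followed by O-triflation, should give the C4=C5 enol triflate regioselectively.

Step 15
Reactants: 22 C4 enol triflate
Product: 23 methyl 11-[(E)-dec-8-en-1-yl]tetracyclo[5.4.2.0^3,13.0^10,12]trideca-4,8-diene-6-carboxylate, 6-epimer of the target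
Conditions: Pd(OAc)2 (5 mol%), PPh3, HCO2H, n-Bu3N, DMF, 60 °C
Reagents that add atoms: none
Why: Palladium-catalysed formate reduction of the enol triflate (oxidative addition, decarboxylation of formate, C–H reductive elimination) should leave the C4=C5 double bond where the ketone was.

Step 16
Reactants: 23 6-epimer of the target
Product: 24 target, methyl 11-[(E)-dec-8-en-1-yl]tetracyclo[5.4.2.0^3,13.0^10,12]trideca-4,8-diene-6-carboxylate (H-1, H-3, H-10, H-12, H-13 on one face; H-6, H-7, H-11 on the other)
Conditions: LiN(i-Pr)2, THF, −78 °C; AcOH in THF, −78 °C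
Reagents that add atoms: none
Why: Deprotonation at C6 gives the extended ester enolate, and kinetic protonation at the α-carbon from the less hindered equatorial direction should place the ester axial and cis to the C7–C8 bond, whichever C6 epimer entered.

**Compound list**

1 | 10-bromodec-1-ene | C=CCCCCCCCCBr | starting material
2 | (E)-10-bromodec-2-ene | C/C=C/CCCCCCCBr | intermediate
3 | (E)-dec-8-en-1-ylzinc bromide | C/C=C/CCCCCCC[Zn]Br | intermediate
4 | [(E)-dec-8-en-1-yl](trimethylsilylmethyl)zinc | C/C=C/CCCCCCC[Zn]C[Si](C)(C)C | intermediate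
5 | cyclooctatetraene | C1=CC=CC=CC=C1 | starting material
6 | cyclooctatetraene monoepoxide (cis-9-oxabicyclo[6.1.0]nona-2,4,6-triene, meso) | C1=CC=C[C@H]2O[C@H]2C=C1 | intermediate
7 | trans-4-[(E)-dec-8-en-1-yl]cycloocta-2,5,7-trien-1-ol (carbinol carbon = C13, alkyl-bearing carbon = C11) | C/C=C/CCCCCCC[C@@H]1C=CC=C[C@@H](O)C=C1 | intermediate
8 | tributyl(iodomethyl)stannane | CCCC[Sn](CCCC)(CCCC)CI | starting material
9 | tributylstannylmethyl ether of 7 | C/C=C/CCCCCCC[C@@H]1C=CC=C[C@@H](OC[Sn](CCCC)(CCCC)CCCC)C=C1 | intermediate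
10 | trans-[8-((E)-dec-8-en-1-yl)cycloocta-2,4,6-trien-1-yl]methanol | C/C=C/CCCCCCC[C@@H]1C=CC=CC=C[C@H]1CO | intermediate
11 | cis-fused [7-endo-((E)-dec-8-en-1-yl)bicyclo[4.2.0]octa-2,4-dien-8-exo-yl]methanol | C/C=C/CCCCCCC[C@@H]1[C@@H]2C=CC=C[C@@H]2[C@H]1CO | intermediate
12 | cis-fused [7-exo-((E)-dec-8-en-1-yl)bicyclo[4.2.0]octa-2,4-dien-8-endo-yl]methanol | C/C=C/CCCCCCC[C@@H]1[C@H]2C=CC=C[C@H]2[C@H]1CO | intermediate
13 | [7-exo-((E)-dec-8-en-1-yl)-2,3-epoxybicyclo[4.2.0]oct-4-en-8-endo-yl]methanol, epoxide syn to the cyclobutane | C/C=C/CCCCCCC[C@@H]1[C@H]2C=C[C@H]3O[C@H]3[C@H]2[C@H]1CO | intermediate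
14 | tert-butyldimethylsilyl ether of 13 | C/C=C/CCCCCCC[C@@H]1[C@H]2C=C[C@H]3O[C@H]3[C@H]2[C@H]1CO[Si](C)(C)C(C)(C)C | intermediate
15 | 8-endo-[(tert-butyldimethylsilyloxy)methyl]-7-exo-[(E)-dec-8-en-1-yl]bicyclo[4.2.0]oct-4-en-2-one | C/C=C/CCCCCCC[C@@H]1[C@H]2C=CCC(=O)[C@H]2[C@H]1CO[Si](C)(C)C(C)(C)C | intermediate
16 | methyl (E)-4-oxopent-2-enoate | COC(=O)/C=C/C(C)=O | starting material
17 | methyl 2-[8-endo-((tert-butyldimethylsilyloxy)methyl)-7-exo-((E)-dec-8-en-1-yl)-2-oxobicyclo[4.2.0]oct-4-en-3-exo-yl]-4-oxopentanoate | C/C=C/CCCCCCC[C@@H]1[C@H]2C=C[C@H]([C@H](CC(C)=O)C(=O)OC)C(=O)[C@H]2[C@H]1CO[Si](C)(C)C(C)(C)C | intermediate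
18 | tricyclic enone: target skeleton without the C2–C3 bond, C4=O, C3=C13, C5 methylene, endo CH2OTBS on C1, H-7 cis to the cyclobutane side, 6-epi ester | C/C=C/CCCCCCC[C@@H]1[C@H]2C=C[C@H]3C(=CC(=O)C[C@@H]3C(=O)OC)[C@H]2[C@H]1CO[Si](C)(C)C(C)(C)C | intermediate
19 | tricyclic enone bromide: as 18 with endo CH2Br on C1 | C/C=C/CCCCCCC[C@@H]1[C@H]2C=C[C@H]3C(=CC(=O)C[C@@H]3C(=O)OC)[C@H]2[C@H]1CBr | intermediate
20 | dimethylphenylsilyl enol ether (C3=C4) of the C13-reduced ketone, H-13 cis to H-12 | C/C=C/CCCCCCC[C@@H]1[C@H]2C=C[C@H]3[C@@H](C=C(O[Si](C)(C)c4ccccc4)C[C@@H]3C(=O)OC)[C@H]2[C@H]1CBr | intermediate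
21 | methyl 11-[(E)-dec-8-en-1-yl]-4-oxotetracyclo[5.4.2.0^3,13.0^10,12]tridec-8-ene-6-carboxylate (6-epi) | C/C=C/CCCCCCC[C@@H]1[C@H]2C=C[C@H]3[C@@H]4[C@H]2[C@H]1C[C@@H]4C(=O)C[C@@H]3C(=O)OC | intermediate
22 | methyl 11-[(E)-dec-8-en-1-yl]-4-(trifluoromethylsulfonyloxy)tetracyclo[5.4.2.0^3,13.0^10,12]trideca-4,8-diene-6-carboxylate (6-epi) | C/C=C/CCCCCCC[C@@H]1[C@H]2C=C[C@H]3[C@@H]4[C@H]2[C@H]1C[C@@H]4C(OS(=O)(=O)C(F)(F)F)=C[C@@H]3C(=O)OC | intermediate
23 | 6-epimer of the target | C/C=C/CCCCCCC[C@@H]1[C@H]2C=C[C@H]3[C@@H]4[C@H]2[C@H]1C[C@@H]4C=C[C@@H]3C(=O)OC | intermediate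
24 | methyl 11-[(E)-dec-8-en-1-yl]tetracyclo[5.4.2.0^3,13.0^10,12]trideca-4,8-diene-6-carboxylate | C/C=C/CCCCCCC[C@@H]1[C@H]2C=C[C@H]3[C@@H]4[C@H]2[C@H]1C[C@@H]4C=C[C@H]3C(=O)OC | target

**Count**

Total steps: 16. Longest linear sequence: 15 steps (1, 2, 4–16).

**Steps most likely to fail**

Step 13. The conjugate reduction may stall at the hindered β,β-disubstituted enone, or the freed enolate may be protonated before it closes the ring. The fallback sets out from 18. Dissolving-metal reduction (Li (2.2 equiv), NH3, THF, t-BuOH, −78 °C, short contact time to spare the ester) should give the trans-fused saturated ketone silyl ether F1 by thermodynamic protonation at C13. Ph3PBr2 then gives the saturated ketone bromide F2. KOt-Bu in t-BuOH/THF equilibrates the two ketone enolates, and only the C3 enolate can close a five-membered ring, which comes back to the route at 21.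

Step 11. The amine may enolise the C13 ketone towards C7, which would move the C8=C9 double bond into conjugation or erode the C7 configuration before or after ring closure. The fallback sets out from 15. Michael addition of its lithium dienolate (LiN(i-Pr)2, THF, −78 °C) to methyl (E)-5-(dimethoxyphosphoryl)-4-oxopent-2-enoate gives the keto-phosphonate adduct F3. Intramolecular Horner–Wadsworth–Emmons olefination onto the C13 ketone (LiCl, i-Pr2NEt, MeCN, rt) forms the C3=C13 bond without an aldol–dehydration sequence and comes back at 18.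

Step 6. The lithiated ether may shift onto the diene terminus instead of C1 (regiochemical leakage to a 1,4-disubstituted triene) or undergo a 1,2-shift. The fallback sets out from 7. Acylation with (tert-butyldimethylsilyloxy)acetic acid (DCC, DMAP, CH2Cl2) gives the glycolate ester F4. Ireland–Claisen rearrangement (LiN(SiMe3)2, Me3SiCl, THF, −78 °C to rt) through the same C13–C12=C1 unit gives, after aqueous work-up, the monocyclic triene α-silyloxy acid F5. Its 6π closure on standing at rt gives the bicyclic α-silyloxy acid F6 (both drawn as one α-epimer; this centre is lost). Desilylation (Bu4NF, THF) gives the α-hydroxy acid F7. Oxidative decarboxylation with Pb(OAc)4 gives the cyclobutane aldehyde F8, and immediate reduction with NaBH4 comes back at 12 (with 11).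

Further compounds

F1 | step 13 | trans-fused saturated C4 ketone, silyl ether (18 with H added at C13 and C3) | C/C=C/CCCCCCC[C@@H]1[C@H]2C=C[C@H]3[C@@H](CC(=O)C[C@@H]3C(=O)OC)[C@H]2[C@H]1CO[Si](C)(C)C(C)(C)C
F2 | step 13 | trans-fused saturated C4 ketone, bromide | C/C=C/CCCCCCC[C@@H]1[C@H]2C=C[C@H]3[C@@H](CC(=O)C[C@@H]3C(=O)OC)[C@H]2[C@H]1CBr
F3 | step 11 | keto-phosphonate Michael adduct (17 with CH2P(O)(OMe)2 in place of the ketone methyl) | C/C=C/CCCCCCC[C@@H]1[C@H]2C=C[C@H]([C@H](CC(=O)CP(=O)(OC)OC)C(=O)OC)C(=O)[C@H]2[C@H]1CO[Si](C)(C)C(C)(C)C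
F4 | step 6 | (tert-butyldimethylsilyloxy)acetate ester of 7 | C/C=C/CCCCCCC[C@@H]1C=CC=C[C@@H](OC(=O)CO[Si](C)(C)C(C)(C)C)C=C1
F5 | step 6 | 2-[trans-8-((E)-dec-8-en-1-yl)cycloocta-2,4,6-trien-1-yl]-2-(tert-butyldimethylsilyloxy)acetic acid | C/C=C/CCCCCCC[C@@H]1C=CC=CC=C[C@H]1[C@@H](O[Si](C)(C)C(C)(C)C)C(=O)O
F6 | step 6 | 2-[7-exo-((E)-dec-8-en-1-yl)bicyclo[4.2.0]octa-2,4-dien-8-endo-yl]-2-(tert-butyldimethylsilyloxy)acetic acid | C/C=C/CCCCCCC[C@@H]1[C@H]2C=CC=C[C@H]2[C@H]1[C@@H](O[Si](C)(C)C(C)(C)C)C(=O)O
F7 | step 6 | 2-[7-exo-((E)-dec-8-en-1-yl)bicyclo[4.2.0]octa-2,4-dien-8-endo-yl]-2-hydroxyacetic acid | C/C=C/CCCCCCC[C@@H]1[C@H]2C=CC=C[C@H]2[C@H]1[C@@H](O)C(=O)O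
F8 | step 6 | 7-exo-((E)-dec-8-en-1-yl)bicyclo[4.2.0]octa-2,4-diene-8-endo-carbaldehyde | C/C=C/CCCCCCC[C@@H]1[C@H]2C=CC=C[C@H]2[C@H]1C=O
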